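**Retrosynthetic overview**
1. The (5E)-alkylidene butenolide is unmasked last from a 2,3,4-trisubstituted furan by singlet oxygen and loss of water. The O8 methacrylate and O13 acetate go on just before.
2. The oxolane ring (O, C1, C2, C3, C4) and the cyclodecane ring (C1–C10) are opened together at C2–C3 and at O–C1. This leads back to furan 19 with two open arms, a tertiary vinyl carbinol (C4) and a trans vinyl oxirane (C1/C10).
3. Enabling feature: the ether carbon C1 sits next to the tertiary carbinol C10, which is the pattern of a trans-1,10-oxirane opened at C1 with inversion. The C2–C3 ethano bridge of the oxolane lies between two O-bearing carbons, so it is the reduced form of a Z-alkene made from two vinyl groups. The cis C6–C7 edge of the five-membered ring holds both arms on one side.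
4. Stereocentres: C4 comes from (R)-lactic acid by enolate alkylation, C8 from a catalytic vinylogous Mukaiyama aldol reaction, and C1/C10 from a Sharpless epoxidation. The furan comes from a Feist–Benary synthesis.
5. Ring order: furan, then cyclodecene and dihydrofuran in one operation, then oxolane by reduction, then butenolide.

Key step: step 14

Locants follow the germacrane skeleton of the target. C1 is the oxolane CH, C2/C3 are the oxolane CH2CH2 and C4 is the oxolane C(CH3). C5 is the exocyclic =CH and C6 the O-bearing alkylidene carbon. C7 and C11 are the lactone C=C and C12 is the lactone C=O. C8 is the CH–O-methacryloyl carbon, C9 the CH2, C10 the C(OH)CH3 and C13 the CH2OAc. TBS = tert-butyldimethylsilyl.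
Assumption: 1 and 2 are taken as catalogue chemicals, and the chiral bisphosphoramide of step 7 is used as the antipode that leads to Si-face attack on the aldehyde.

Step 1
Reactants: 1 N-methoxy-N-methyl-3-oxobutanamide; 2 3-chloro-2-oxopropyl acetate
Product: 4 [4-(N-methoxy-N-methylcarbamoyl)-5-methylfuran-3-yl]methyl acetate, via hydroxydihydrofuran 3 (not isolated)
Conditions: pyridine, 50 °C; then TsOH·H2O (cat.), toluene, 80 °C
Reagents that add atoms: none
Why: Feist–Benary furan synthesis, in which the keto amide enol adds to the doubly activated ketone, the enol oxygen displaces chloride and acid removes water, so that the C5 methyl, C8 amide and C13 acetoxymethyl groups are placed on neighbouring ring carbons by construction.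

Step 2
Reactants: 4 [4-(N-methoxy-N-methylcarbamoyl)-5-methylfuran-3-yl]methyl acetate
Product: 5 [5-(bromomethyl)-4-(N-methoxy-N-methylcarbamoyl)furan-3-yl]methyl acetate
Conditions: NBS, AIBN (cat.), PhCF3, 85 °C
Reagents that add atoms: N-bromosuccinimide O=C1CCC(=O)N1Br
Why: Wohl–Ziegler bromination should take the furan-2-methyl group, which gives the best stabilised radical, while the amide deactivates the ring and the acetate deactivates the other CH2 toward bromine atoms.

Step 3
Reactants: 6 (R)-lactic acid; 7 pivalaldehyde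
Product: 8 (2R,5R)-2-tert-butyl-5-methyl-1,3-dioxolan-4-one
Conditions: TsOH·H2O (cat.), pentane, reflux, water separator; crystallisation of the cis isomer
Reagents that add atoms: none
Why: Acid-catalysed acetalisation of the hydroxy acid gives the thermodynamic, crystalline cis acetal, which stores the lactate configuration in the new acetal centre.

Step 4
Reactants: 8 (2R,5R)-2-tert-butyl-5-methyl-1,3-dioxolan-4-one; 5 [5-(bromomethyl)-4-(N-methoxy-N-methylcarbamoyl)furan-3-yl]methyl acetate
Product: 9 (2R,5S)-5-{[4-(acetoxymethyl)-3-(N-methoxy-N-methylcarbamoyl)furan-2-yl]methyl}-2-tert-butyl-5-methyl-1,3-dioxolan-4-one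
Conditions: LiN(iPr)2, THF, −78 °C; then 5, −78 → −30 °C
Reagents that add atoms: none
Why: Enolate alkylation with self-regeneration of the stereocentre, in which the reactive furfuryl-type bromide approaches the planar enolate anti to the tert-butyl group and so sets the quaternary C4 with overall retention.

Step 5
Reactants: 9 (2R,5S)-5-{[4-(acetoxymethyl)-3-(N-methoxy-N-methylcarbamoyl)furan-2-yl]methyl}-2-tert-butyl-5-methyl-1,3-dioxolan-4-one
Product: 10 (2R,5S)-5-{[4-(acetoxymethyl)-3-formylfuran-2-yl]methyl}-2-tert-butyl-5-methyl-1,3-dioxolan-4-one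
Conditions: Cp2Zr(H)Cl (1.5 equiv), THF, 23 °C; moist SiO2
Reagents that add atoms: none
Why: Zirconium hydride reduction of a tertiary (Weinreb) amide stops at a stable metalated hemiaminal and is known to spare esters and lactones, so only C8 should become an aldehyde.

Step 6
Reactants: 11 methyl 3-methylbut-2-enoate
Product: 12 tert-butyl[(1-methoxy-3-methylbuta-1,3-dien-1-yl)oxy]dimethylsilane
Conditions: LiN(iPr)2, THF–DMPU, −78 °C; TBSCl
Reagents that add atoms: tert-butyldimethylsilyl chloride CC(C)(C)[Si](C)(C)Cl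
Why: Kinetic γ-deprotonation of the enoate followed by O-silylation is the standard silyl dienol ether (silyl ketene acetal) formation.

Step 7
Reactants: 10 (2R,5S)-5-{[4-(acetoxymethyl)-3-formylfuran-2-yl]methyl}-2-tert-butyl-5-methyl-1,3-dioxolan-4-one; 12 tert-butyl[(1-methoxy-3-methylbuta-1,3-dien-1-yl)oxy]dimethylsilane
Product: 13 methyl (2E,5S)-5-[4-(acetoxymethyl)-2-{[(2R,4S)-2-tert-butyl-4-methyl-5-oxo-1,3-dioxolan-4-yl]methyl}furan-3-yl]-5-hydroxy-3-methylpent-2-enoate
Conditions: SiCl4 (1.2 equiv), chiral 1,1′-binaphthyl-2,2′-diamine-derived bisphosphoramide (5 mol %), iPr2NEt (10 mol %), CH2Cl2, −78 °C; aq. NaHCO3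
Reagents that add atoms: none
Why: Catalytic enantioselective vinylogous Mukaiyama aldol reaction (Lewis-base-activated SiCl4), which is γ- and E-selective for this dienolate and works best with aromatic aldehydes, so that catalyst-controlled Si-face attack should set 8S and deliver C9–C10=C1–C2 in one step.

Step 8
Reactants: 13 methyl (2E,5S)-5-[4-(acetoxymethyl)-2-{[(2R,4S)-2-tert-butyl-4-methyl-5-oxo-1,3-dioxolan-4-yl]methyl}furan-3-yl]-5-hydroxy-3-methylpent-2-enoate
Product: 14 methyl (2E,5S)-5-[2-{[(2R,4S)-2-tert-butyl-4-methyl-5-oxo-1,3-dioxolan-4-yl]methyl}-4-(hydroxymethyl)furan-3-yl]-5-hydroxy-3-methylpent-2-enoate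
Conditions: K2CO3 (0.2 equiv), MeOH, 0 °C
Reagents that add atoms: none
Why: Base-catalysed transesterification should remove the unhindered primary acetate much faster than it touches the dioxolanone, which has a quaternary carbon next to its carbonyl, or the conjugated ester.

Step 9
Reactants: 14 methyl (2E,5S)-5-[2-{[(2R,4S)-2-tert-butyl-4-methyl-5-oxo-1,3-dioxolan-4-yl]methyl}-4-(hydroxymethyl)furan-3-yl]-5-hydroxy-3-methylpent-2-enoate
Product: 15 methyl (2E,5S)-5-(TBS-oxy)-5-[2-{[(2R,4S)-2-tert-butyl-4-methyl-5-oxo-1,3-dioxolan-4-yl]methyl}-4-(TBS-oxymethyl)furan-3-yl]-3-methylpent-2-enoate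
Conditions: TBSOTf (2.5 equiv), 2,6-lutidine, CH2Cl2, −78 → 0 °C
Reagents that add atoms: tert-butyldimethylsilyl triflate CC(C)(C)[Si](C)(C)OS(=O)(=O)C(F)(F)F
Why: Silyl triflate silylation caps O8 and O13 together, and no other free hydroxyl is present at this stage.

Step 10
Reactants: 15 methyl (2E,5S)-5-(TBS-oxy)-5-[2-{[(2R,4S)-2-tert-butyl-4-methyl-5-oxo-1,3-dioxolan-4-yl]methyl}-4-(TBS-oxymethyl)furan-3-yl]-3-methylpent-2-enoate
Product: 16 (2S)-3-{4-(TBS-oxymethyl)-3-[(1S,3E)-1-(TBS-oxy)-5-hydroxy-3-methylpent-3-en-1-yl]furan-2-yl}-2-methylpropane-1,2-diol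
Conditions: iBu2AlH (excess), CH2Cl2, −78 → 0 °C; Rochelle salt
Reagents that add atoms: none
Why: Hydride reduction gives the E-allylic alcohol by 1,2-reduction of the enoate and releases the C3/C4 diol by exhaustive reduction of the dioxolanone, without touching any stereocentre.

Step 11
Reactants: 16 (2S)-3-{4-(TBS-oxymethyl)-3-[(1S,3E)-1-(TBS-oxy)-5-hydroxy-3-methylpent-3-en-1-yl]furan-2-yl}-2-methylpropane-1,2-diol
Product: 17 (2S)-3-{4-(TBS-oxymethyl)-3-[(1S)-1-(TBS-oxy)-2-[(2R,3R)-3-(hydroxymethyl)-2-methyloxiran-2-yl]ethyl]furan-2-yl}-2-methylpropane-1,2-diol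
Conditions: Ti(OiPr)4 (1.5 equiv), D-(−)-diethyl tartrate (1.8 equiv), tBuOOH, 4 Å molecular sieves, CH2Cl2, −20 °C
Reagents that add atoms: tert-butyl hydroperoxide CC(C)(C)OO
Why: Sharpless asymmetric epoxidation, in which only the primary E-allylic alcohol is a ligand-accelerated substrate and D-(−)-tartrate delivers oxygen to the face that gives the (1R,10R) oxirane under reagent control, with titanium in excess because the 1,2-diol binds part of it.

Step 12
Reactants: 17 (2S)-3-{4-(TBS-oxymethyl)-3-[(1S)-1-(TBS-oxy)-2-[(2R,3R)-3-(hydroxymethyl)-2-methyloxiran-2-yl]ethyl]furan-2-yl}-2-methylpropane-1,2-diol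
Product: 18 (2S)-3-{4-(TBS-oxymethyl)-3-[(1S)-1-(TBS-oxy)-2-[(2R,3S)-3-formyl-2-methyloxiran-2-yl]ethyl]furan-2-yl}-2-hydroxy-2-methylpropanal
Conditions: SO3·pyridine, DMSO, Et3N, CH2Cl2, 0 °C
Reagents that add atoms: none
Why: Parikh–Doering oxidation converts both primary alcohols (C2 and C3) to aldehydes in one step under non-acidic conditions that leave the tertiary alcohol, the oxirane and the furan alone.

Step 13
Reactants: 18 (2S)-3-{4-(TBS-oxymethyl)-3-[(1S)-1-(TBS-oxy)-2-[(2R,3S)-3-formyl-2-methyloxiran-2-yl]ethyl]furan-2-yl}-2-hydroxy-2-methylpropanal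
Product: 19 (2S)-1-{4-(TBS-oxymethyl)-3-[(1S)-1-(TBS-oxy)-2-[(2R,3R)-3-ethenyl-2-methyloxiran-2-yl]ethyl]furan-2-yl}-2-methylbut-3-en-2-ol
Conditions: MePPh3Br, KN(SiMe3)2 (4 equiv each), THF, −78 → 0 °C
Reagents that add atoms: methyltriphenylphosphonium bromide C[P+](c1ccccc1)(c1ccccc1)c1ccccc1.[Br-]
Why: Double Wittig methylenation, in which the non-enolisable C3 aldehyde and the epoxy aldehyde both add the ylide at low temperature faster than any base-induced side reaction can occur.

Step 14
Reactants: 19 (2S)-1-{4-(TBS-oxymethyl)-3-[(1S)-1-(TBS-oxy)-2-[(2R,3R)-3-ethenyl-2-methyloxiran-2-yl]ethyl]furan-2-yl}-2-methylbut-3-en-2-ol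
Product: 21 (1S,4S,8S,10R)-1,4-epoxy-bridged furanocyclodec-2-ene with 10-OH 8-OTBS 13-OTBS, via Z-cyclodecene epoxy alcohol 20 (not isolated)
Conditions: second-generation Hoveyda–Grubbs catalyst (10 mol %), 2,6-dichloro-1,4-benzoquinone (10 mol %), toluene (1 mM), 80 °C, argon sparge; then pyridinium p-toluenesulfonate (10 mol %), 23 °C, same flask
Reagents that add atoms: none
Why: The ruthenium alkylidene joins the two monosubstituted vinyl groups by ring-closing metathesis (loss of ethene) to the ten-membered (2Z)-cycloalkene 20, in which the C4 hydroxyl sits 1,4-cis across the new alkene from C1, and this oxygen then opens the allylically activated oxirane at C1 in a transannular SN2 reaction that frees the C10 alcohol. The closest known reaction types are ring-closing metathesis of tertiary vinyl carbinols and of vinyl oxiranes to medium rings, and the mild-acid cyclisation of (Z)-4,5-epoxy-2-en-1-ols to 2-(1-hydroxyalkyl)-2,5-dihydrofurans. The carbocycle closes as a ten-membered metathesis ring closure on the cis C6–C7 edge of the furan, which holds both arms on one side, and the dihydrofuran ring closes 5-exo-tet. C1 is the only stereocentre that changes and it is set by inversion of the (1R) oxirane carbon, while C4, C8 and C10 are carried through, so the 2,5-cis bridge follows from the (4S) and (1R,10R) centres installed earlier. The step needs Z over E geometry, 5-exo attack at C1 over 6-endo attack at C10, and O4 over O8 as the nucleophile: metathesis is reversible and only the Z isomer is drained irreversibly, C1 is secondary and allylic whereas C10 is tertiary and would need the larger ring, and O8 is silylated. The free allylic hydroxyl at C4 should in addition speed up metathesis at the hindered quaternary site.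

Step 15
Reactants: 21 (1S,4S,8S,10R)-1,4-epoxy-bridged furanocyclodec-2-ene with 10-OH 8-OTBS 13-OTBS
Product: 22 (1S,4R,8S,10R)-1,4-epoxy-bridged furanocyclodecane with 10-OH 8-OTBS 13-OTBS
Conditions: 2-nitrobenzenesulfonohydrazide (excess), Et3N, CH2Cl2, 23 °C
Reagents that add atoms: none
Why: Diimide reduction transfers H2 in a concerted syn manner to the strained cis-disubstituted C2=C3 alkene and is inert toward the furan, the silyl ethers and the furylmethyl C–O bonds that catalytic hydrogenation could cleave.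

Step 16
Reactants: 22 (1S,4R,8S,10R)-1,4-epoxy-bridged furanocyclodecane with 10-OH 8-OTBS 13-OTBS
Product: 23 (1S,4R,8S,10R)-1,4-epoxy-bridged furanocyclodecane-8,10,13-triol
Conditions: Bu4NF, THF, 0 → 23 °C
Reagents that add atoms: none
Why: Fluoride-induced desilylation removes both TBS groups, and nothing else in the molecule is fluoride- or base-labile.

Step 17
Reactants: 23 (1S,4R,8S,10R)-1,4-epoxy-bridged furanocyclodecane-8,10,13-triol
Product: 24 13-O-acetyl derivative of triol 23
Conditions: AcCl (1.05 equiv), 2,4,6-collidine, CH2Cl2, −78 °C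
Reagents that add atoms: acetyl chloride CC(=O)Cl
Why: Selective acylation, since at −78 °C with collidine acetyl chloride distinguishes the primary furylmethyl alcohol from the hindered secondary and tertiary ones.

Step 18
Reactants: 24 13-O-acetyl derivative of triol 23
Product: 25 8-O-methacryloyl-13-O-acetyl furan
Conditions: methacrylic anhydride, Et3N, DMAP (cat.), CH2Cl2, 23 °C
Reagents that add atoms: methacrylic anhydride C=C(C)C(=O)OC(=O)C(C)=C
Why: DMAP-catalysed acylation esterifies the only remaining acylable hydroxyl (O8), because the tertiary C10 hydroxyl is too hindered under these conditions.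

Step 19
Reactants: 25 8-O-methacryloyl-13-O-acetyl furan
Product: 27 6-hydroxybutenolide (either C6 epimer), via furan endoperoxide 26 (not isolated)
Conditions: O2, visible light, tetraphenylporphyrin (cat.), iPr2NEt, CH2Cl2, −78 °C
Reagents that add atoms: dioxygen O=O
Why: [4+2] cycloaddition of singlet oxygen to the furan followed by base-induced Kornblum–DeLaMare fragmentation at the only ring C–H (C12) places the carbonyl at C12 and the hemiketal at C6, while the electron-poor methacrylate is inert to singlet oxygen.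

Step 20
Reactants: 27 6-hydroxybutenolide (either C6 epimer)
Product: 29 target CNP0516045.1, via acetoxybutenolide 28 (not isolated)
Conditions: Ac2O, pyridine, CH2Cl2, 0 → 23 °C
Reagents that add atoms: none
Why: Acylative dehydration of a γ-hydroxybutenolide, in which the pseudo-acid hydroxyl is acetylated in preference to the tertiary C10 hydroxyl and acetic acid is lost through the acyloxy-stabilised C6 cation and the C5 proton, and the ten-membered ring allows only the isomer with C4 cis to C7, which is the (5E)-alkene.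

**Compound list**
1 | N-methoxy-N-methyl-3-oxobutanamide | CC(=O)CC(=O)N(C)OC | starting material
2 | 3-chloro-2-oxopropyl acetate | CC(=O)OCC(=O)CCl | starting material
3 | [3-hydroxy-4-(N-methoxy-N-methylcarbamoyl)-5-methyl-2,3-dihydrofuran-3-yl]methyl acetate (racemic) | CON(C)C(=O)C1=C(C)OCC1(O)COC(C)=O | intermediate
4 | [4-(N-methoxy-N-methylcarbamoyl)-5-methylfuran-3-yl]methyl acetate | CON(C)C(=O)c1c(C)occ1COC(C)=O | intermediate
5 | [5-(bromomethyl)-4-(N-methoxy-N-methylcarbamoyl)furan-3-yl]methyl acetate | CON(C)C(=O)c1c(CBr)occ1COC(C)=O | intermediate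
6 | (R)-lactic acid | C[C@@H](O)C(=O)O | starting material
7 | pivalaldehyde | CC(C)(C)C=O | starting material
8 | (2R,5R)-2-tert-butyl-5-methyl-1,3-dioxolan-4-one (cis) | C[C@H]1O[C@@H](C(C)(C)C)OC1=O | intermediate
9 | (2R,5S)-5-{[4-(acetoxymethyl)-3-(N-methoxy-N-methylcarbamoyl)furan-2-yl]methyl}-2-tert-butyl-5-methyl-1,3-dioxolan-4-one | C[C@@]1(Cc2occ(COC(C)=O)c2C(=O)N(C)OC)O[C@@H](C(C)(C)C)OC1=O | intermediate
10 | (2R,5S)-5-{[4-(acetoxymethyl)-3-formylfuran-2-yl]methyl}-2-tert-butyl-5-methyl-1,3-dioxolan-4-one | C[C@@]1(Cc2occ(COC(C)=O)c2C=O)O[C@@H](C(C)(C)C)OC1=O | intermediate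
11 | methyl 3-methylbut-2-enoate | COC(=O)C=C(C)C | starting material
12 | tert-butyl[(1-methoxy-3-methylbuta-1,3-dien-1-yl)oxy]dimethylsilane | C=C(C)C=C(OC)O[Si](C)(C)C(C)(C)C | intermediate
13 | methyl (2E,5S)-5-[4-(acetoxymethyl)-2-{[(2R,4S)-2-tert-butyl-4-methyl-5-oxo-1,3-dioxolan-4-yl]methyl}furan-3-yl]-5-hydroxy-3-methylpent-2-enoate | C[C@@]1(Cc2occ(COC(C)=O)c2[C@@H](O)C/C(C)=C/C(=O)OC)O[C@@H](C(C)(C)C)OC1=O | intermediate
14 | methyl (2E,5S)-5-[2-{[(2R,4S)-2-tert-butyl-4-methyl-5-oxo-1,3-dioxolan-4-yl]methyl}-4-(hydroxymethyl)furan-3-yl]-5-hydroxy-3-methylpent-2-enoate | C[C@@]1(Cc2occ(CO)c2[C@@H](O)C/C(C)=C/C(=O)OC)O[C@@H](C(C)(C)C)OC1=O | intermediate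
15 | bis-TBS ether of 14 (O8 and O13) | C[C@@]1(Cc2occ(CO[Si](C)(C)C(C)(C)C)c2[C@@H](O[Si](C)(C)C(C)(C)C)C/C(C)=C/C(=O)OC)O[C@@H](C(C)(C)C)OC1=O | intermediate
16 | (2S)-3-{4-(TBS-oxymethyl)-3-[(1S,3E)-1-(TBS-oxy)-5-hydroxy-3-methylpent-3-en-1-yl]furan-2-yl}-2-methylpropane-1,2-diol | C[C@@](O)(CO)Cc1occ(CO[Si](C)(C)C(C)(C)C)c1[C@@H](O[Si](C)(C)C(C)(C)C)C/C(C)=C/CO | intermediate
17 | (2S)-3-{4-(TBS-oxymethyl)-3-[(1S)-1-(TBS-oxy)-2-[(2R,3R)-3-(hydroxymethyl)-2-methyloxiran-2-yl]ethyl]furan-2-yl}-2-methylpropane-1,2-diol | C[C@@](O)(CO)Cc1occ(CO[Si](C)(C)C(C)(C)C)c1[C@@H](O[Si](C)(C)C(C)(C)C)C[C@@]2(C)O[C@@H]2CO | intermediate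
18 | (2S)-3-{4-(TBS-oxymethyl)-3-[(1S)-1-(TBS-oxy)-2-[(2R,3S)-3-formyl-2-methyloxiran-2-yl]ethyl]furan-2-yl}-2-hydroxy-2-methylpropanal | C[C@@](O)(C=O)Cc1occ(CO[Si](C)(C)C(C)(C)C)c1[C@@H](O[Si](C)(C)C(C)(C)C)C[C@@]2(C)O[C@@H]2C=O | intermediate
19 | (2S)-1-{4-(TBS-oxymethyl)-3-[(1S)-1-(TBS-oxy)-2-[(2R,3R)-3-ethenyl-2-methyloxiran-2-yl]ethyl]furan-2-yl}-2-methylbut-3-en-2-ol | C[C@@](O)(C=C)Cc1occ(CO[Si](C)(C)C(C)(C)C)c1[C@@H](O[Si](C)(C)C(C)(C)C)C[C@@]2(C)O[C@@H]2C=C | intermediate
20 | (1R,2Z,4S,8S,10R)-cyclodecene fused to the furan at C6–C7; 1,10-oxirane; 4-OH and 4-CH3; 8-OTBS; 13-OTBS | C[C@]1(O)Cc2occ(CO[Si](C)(C)C(C)(C)C)c2[C@@H](O[Si](C)(C)C(C)(C)C)C[C@@]3(C)O[C@@H]3/C=C\1 | intermediate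
21 | (1S,4S,8S,10R)-furanocyclodecene with O bridge C1–C4 (2,5-dihydrofuran ring O/C1/C2=C3/C4); 10-OH and 10-CH3; 8-OTBS; 13-OTBS | CC(C)(C)[Si](C)(C)O[C@H]1C[C@@](C)(O)[C@@H]2C=C[C@](C)(Cc3occ(CO[Si](C)(C)C(C)(C)C)c31)O2 | intermediate
22 | (1S,4R,8S,10R)-furanocyclodecane with O bridge C1–C4 (oxolane ring); 10-OH; 8-OTBS; 13-OTBS | CC(C)(C)[Si](C)(C)O[C@H]1C[C@@](C)(O)[C@@H]2CC[C@](C)(Cc3occ(CO[Si](C)(C)C(C)(C)C)c31)O2 | intermediate
23 | (1S,4R,8S,10R)-8,10,13-triol of the oxolane-bridged furanocyclodecane | O[C@H]1C[C@@](C)(O)[C@@H]2CC[C@](C)(Cc3occ(CO)c31)O2 | intermediate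
24 | 13-O-acetate of 23 | O[C@H]1C[C@@](C)(O)[C@@H]2CC[C@](C)(Cc3occ(COC(C)=O)c31)O2 | intermediate
25 | 8-O-methacrylate 13-O-acetate of 23 | C=C(C)C(=O)O[C@H]1C[C@@](C)(O)[C@@H]2CC[C@](C)(Cc3occ(COC(C)=O)c31)O2 | intermediate
26 | C6/C12 endoperoxide of furan 25 | C=C(C)C(=O)O[C@H]1C[C@@](C)(O)[C@@H]2CC[C@](C)(CC34OOC(O3)C(COC(C)=O)=C41)O2 | intermediate
27 | 6-hydroxy-6,12-olide (γ-hydroxybutenolide; C6 epimers) | C=C(C)C(=O)O[C@H]1C[C@@](C)(O)[C@@H]2CC[C@](C)(CC3(O)OC(=O)C(COC(C)=O)=C31)O2 | intermediate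
28 | 6-acetoxy-6,12-olide (C6 epimers) | C=C(C)C(=O)O[C@H]1C[C@@](C)(O)[C@@H]2CC[C@](C)(CC3(OC(C)=O)OC(=O)C(COC(C)=O)=C31)O2 | intermediate
29 | CNP0516045.1, (1S,4R,5E,8S,10R)-13-acetoxy-1,4-epoxy-10-hydroxy-8-methacryloyloxygermacra-5,7(11)-dien-6,12-olide | C=C(C)C(=O)O[C@H]1C[C@@](C)(O)[C@@H]2CC[C@](C)(/C=C3/OC(=O)C(COC(C)=O)=C31)O2 | target

Total step count: 20. Longest linear sequence: 18 steps (steps 1, 2, 4, 5 and 7–20).

**Steps most likely to fail**

Step 14. Oligomerisation may outrun the ten-membered ring closure at the hindered C4 vinyl group. The ring may also close to the E-cycloalkene, in which O4 cannot reach the rear side of the C1–O bond, so that ether formation stalls. The fallback sets out from 19 and separates the two bond formations. The metathesis is run without acid and the cycloalkene is taken on whatever its geometry, shown here as the E-cyclodecene epoxy alcohol F1. Diimide then saturates C2=C3 to the saturated 1,10-epoxy-4-ol F2. Its flexible C1–C4 chain allows the classical camphorsulfonic-acid-catalysed 5-exo-tet opening of a 4,5-epoxy alcohol with inversion at C1. This rejoins the route at 22.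

Step 20. The amine may add to the newly formed cross-conjugated lactone and expel the allylic C13 acetate, or scramble the two esters, in competition with loss of the C5 proton. The fallback sets out from 22 and builds the lactone before the sensitive esters exist. Singlet oxygen with iPr2NEt converts 22 through the silylated endoperoxide F3 into the silylated hydroxybutenolide F4. Catalytic TsOH in benzene over molecular sieves dehydrates F4 to the bis-silylated alkylidene butenolide F5. HF·pyridine frees the 8,13-diol F6, and AcCl with collidine at −78 °C gives the 13-acetate F7. Methacrylic anhydride then esterifies O8, which rejoins the route at 29.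

Step 7. Facial selectivity or conversion may be poor, because the aldehyde is flanked by two ring substituents. The fallback sets out from 10 and 12 and replaces catalyst control by separation and inversion. BF3·OEt2 promotes the same vinylogous aldol addition without facial control. The two C8 epimers are diastereomers because of C4 and are separated by chromatography. The unwanted (8R)-aldol adduct F8 is inverted by a Mitsunobu reaction with 4-nitrobenzoic acid to the (8S)-4-nitrobenzoate F9. K2CO3 in MeOH then cleaves the nitrobenzoate and the acetate together, which rejoins the route at 14. The directly obtained 13 enters step 8 as planned.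

**Further compounds**
F1 | step 14 | (1R,2E,4S,8S,10R)-cyclodecene epoxy alcohol, E isomer of 20 | C[C@]1(O)Cc2occ(CO[Si](C)(C)C(C)(C)C)c2[C@@H](O[Si](C)(C)C(C)(C)C)C[C@@]3(C)O[C@@H]3/C=C/1
F2 | step 14 | saturated 1,10-epoxy-4-ol (2,3-dihydro-20) | C[C@]1(O)Cc2occ(CO[Si](C)(C)C(C)(C)C)c2[C@@H](O[Si](C)(C)C(C)(C)C)C[C@@]3(C)O[C@@H]3CC1
F3 | step 20 | C6/C12 endoperoxide of furan 22 | CC(C)(C)[Si](C)(C)O[C@H]1C[C@@](C)(O)[C@@H]2CC[C@](C)(CC34OOC(O3)C(CO[Si](C)(C)C(C)(C)C)=C41)O2
F4 | step 20 | 8,13-bis-TBS 6-hydroxybutenolide (C6 epimers) | CC(C)(C)[Si](C)(C)O[C@H]1C[C@@](C)(O)[C@@H]2CC[C@](C)(CC3(O)OC(=O)C(CO[Si](C)(C)C(C)(C)C)=C31)O2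
F5 | step 20 | 8,13-bis-TBS (5E)-alkylidene butenolide | CC(C)(C)[Si](C)(C)O[C@H]1C[C@@](C)(O)[C@@H]2CC[C@](C)(/C=C3/OC(=O)C(CO[Si](C)(C)C(C)(C)C)=C31)O2
F6 | step 20 | (5E)-alkylidene butenolide 8,10,13-triol | O[C@H]1C[C@@](C)(O)[C@@H]2CC[C@](C)(/C=C3/OC(=O)C(CO)=C31)O2
F7 | step 20 | 13-O-acetate of F6 | O[C@H]1C[C@@](C)(O)[C@@H]2CC[C@](C)(/C=C3/OC(=O)C(COC(C)=O)=C31)O2
F8 | step 7 | (8R)-epimer of 13 | C[C@@]1(Cc2occ(COC(C)=O)c2[C@H](O)C/C(C)=C/C(=O)OC)O[C@@H](C(C)(C)C)OC1=O
F9 | step 7 | (8S)-4-nitrobenzoate of 13 | C[C@@]1(Cc2occ(COC(C)=O)c2[C@@H](OC(=O)c3ccc(cc3)[N+](=O)[O-])C/C(C)=C/C(=O)OC)O[C@@H](C(C)(C)C)OC1=O
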